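**Plan**
- Retrosynthetic cuts: ring C at O1–C2 and C3–OH (oxidative flavonol closure), then C2–C3 (chalcone Cα–Cβ) and C4–C4a (acetyl on ring A); ring A at C8–C8a, then the lactone C–O and malonyl C–C bonds of a pyranone; the side-chain alkene C4''=C5''; the ring alkene of limonene.
- Forward: the limonene ring is opened to a chain, the prenyl arm is made by olefination, a 4-methoxypyran-2-one is built on the methyl ketone, ring A is made from it (step 7), the acetyl group is introduced, the chalcone is formed with the purchased ring B, and ring C closes last.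
- Stereochemistry: the only stereocentre, C2'', is C4 of (S)-limonene; it never sits next to a carbonyl group or carbanion and is carried through unchanged (the S/R label changes only because CIP priorities change).
- Enabling feature: ring A (C4a, C5, C6, C7, C8, C8a) bears oxygen on C5, C7 and C8a and carbon on C8, the alternating pattern of a 3,5-dioxo acid folded by acylation of C8 with C8a. Before ring C is fused it is mirror-symmetric through C5 and C8, so either hydroxyl can become O1. C8–C1''–C2'', with the isopropenyl group and two CH2 arms on C2'', is C6–C5–C4 of limonene after cleavage of C1=C2.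

Key step: step 7

Remark: "(2R)-lavandulyl" stands for (2R)-5-methyl-2-(prop-1-en-2-yl)hex-4-en-1-yl; epoxide 2 and diol 3 are used as mixtures at C1/C2, which is harmless because step 2 turns both carbons into carbonyl carbons.

**Step 1**
Reactants: 1 (S)-limonene
Product: 2 (4S)-limonene 1,2-oxide (cis/trans mixture)
Conditions: mCPBA (1.0 equiv), NaHCO3, CH2Cl2, 0 °C
Reagents that add atoms: mCPBA, O=C(OO)c1cccc(Cl)c1
Why: Prilezhaev epoxidation, in which the peracid attacks the electron-rich trisubstituted ring alkene much faster than the 1,1-disubstituted isopropenyl group; the two new epoxide centres form unselectively and are erased in step 2.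

**Step 2**
Reactants: 2 (4S)-limonene 1,2-oxide
Product: 4 (3S)-6-oxo-3-(prop-1-en-2-yl)heptanal, via diol 3 (not isolated)
Conditions: H5IO6 (1.2 equiv), THF/H2O, 0 °C to rt
Reagents that add atoms: water, O
Why: Acid-catalysed epoxide hydrolysis to the vicinal diol followed in the same flask by Malaprade glycol cleavage, a conversion established for limonene oxide; C4 of limonene is not touched.

**Step 3**
Reactants: 4 (3S)-6-oxo-3-(prop-1-en-2-yl)heptanal; 5 isopropyltriphenylphosphonium iodide
Product: 7 (5S)-8-methyl-5-(prop-1-en-2-yl)non-7-en-2-one, via phosphorus ylide 6 (not isolated)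
Conditions: 5 (1.05 equiv), n-BuLi (1.0 equiv), THF, 0 °C; then 4, −78 to 0 °C
Reagents that add atoms: none
Why: Wittig olefination, in which the hindered unstabilised ylide at −78 °C should react with the aldehyde far faster than with the methyl ketone, so that one equivalent converts only the formyl group into the trisubstituted alkene; no stereochemistry is created.

**Step 4**
Reactants: 7 (5S)-8-methyl-5-(prop-1-en-2-yl)non-7-en-2-one
Product: 9 trimethyl{[(5S)-8-methyl-5-(prop-1-en-2-yl)nona-1,7-dien-2-yl]oxy}silane, via lithium enolate 8 (not isolated)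
Conditions: LDA (1.1 equiv), TMSCl (1.3 equiv, present from the start), THF, −78 °C; pentane, filtration
Reagents that add atoms: chlorotrimethylsilane, C[Si](C)(C)Cl
Why: Kinetic enolate formation at the less hindered methyl group by the bulky amide at −78 °C, with immediate O-silylation, should give the terminal silyl enol ether.

**Step 5**
Reactants: 9 silyl enol ether; 10 malonyl dichloride
Product: 12 4-hydroxy-6-[(3S)-6-methyl-3-(prop-1-en-2-yl)hept-5-en-1-yl]-2H-pyran-2-one, via dioxo acid chloride 11 (not isolated)
Conditions: 10 (1.05 equiv), Et2O, −78 to −20 °C; cold aq. NaHCO3, then citric acid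
Reagents that add atoms: none
Why: C-acylation of the enol silane by one acid chloride group followed by lactonisation of the enol oxygen onto the second (6-exo-trig O-acylation) is a known route to 6-alkyl-4-hydroxypyran-2-ones, and holding the mixture at or below −20 °C should limit addition of the released HCl to the alkenes.

**Step 6**
Reactants: 12 hydroxypyranone
Product: 13 4-methoxy-6-[(3S)-6-methyl-3-(prop-1-en-2-yl)hept-5-en-1-yl]-2H-pyran-2-one
Conditions: Me2SO4 (1.2 equiv), K2CO3 (2 equiv), acetone, 50 °C
Reagents that add atoms: dimethyl sulfate, COS(=O)(=O)OC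
Why: O-alkylation (Williamson type) of the acidic vinylogous carboxylic acid with dimethyl sulfate and carbonate in acetone is the standard way to the 4-methoxypyran-2-one regioisomer.

**Step 7**
Reactants: 13 methoxypyranone
Product: 15 5-methoxy-2-[(2R)-5-methyl-2-(prop-1-en-2-yl)hex-4-en-1-yl]benzene-1,3-diol, via open-chain keto ester 14 (not isolated)
Conditions: NaOMe (6 equiv), dry degassed MeOH (0.05 M), sealed tube, 100 °C; then 1 M HCl, 0 °C, to pH 5
Reagents that add atoms: none
Why: Proposed new method: methoxide adds to the lactone carbonyl of 13 and opens the ring to the (2E)-3-methoxy-5-oxo ester 14, in which the ester carbon (future C8a) and the keto side chain remain cis on the enol-ether double bond; the ketone enolate at the side-chain CH2 (future C8), present in equilibrium with the more stable enolate between the ketone and the enol ether, attacks the ester carbonyl, methoxide leaves, and the resulting 5-methoxycyclohexene-1,3-dione tautomerises to the resorcinolate. The closest known reactions are the base-induced opening and Claisen recyclisation of 4-methoxy-6-methylpyran-2-one to 5-methoxyresorcinol, the biomimetic Claisen closure of β-polyketo esters to phloroglucinols, and the Dieckmann-type cyclisation of 5-oxoalkanoates to 2-alkylcyclohexane-1,3-diones; what is new is a singly activated CH2 as nucleophile towards a β-methoxy enoate. Ring A is the only ring closed, by formation of C8–C8a in a 6-(enolendo)-exo-trig closure, and the other enolate carbon could only give a four-membered ring, so there is no regiochemical competitor. No stereocentre is formed; C2'' is γ to the ketone, has no acidic hydrogen and is untouched, and 100 °C is far below the temperature at which the 1,5-diene would undergo Cope rearrangement. The selectivity needed is C- over O-acylation, which excess dry methoxide should secure because the O-acylation product (13) is reopened and E/Z scrambling of 14 is reversible, whereas the aromatic phenolate is not reopened. Water must be excluded because hydroxide would give an unreactive carboxylate, and the methoxy group is already para to the new alkyl-bearing carbon, so 5-OMe versus 7-OH is fixed before any phenol exists.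

**Step 8**
Reactants: 15 resorcinol
Product: 16 5-methoxy-1,3-bis(methoxymethoxy)-2-[(2R)-lavandulyl]benzene
Conditions: NaH (2.5 equiv), MOMCl (2.5 equiv), DMF, 0 °C to rt
Reagents that add atoms: chloromethyl methyl ether, COCCl
Why: Williamson etherification of both phenolates with the hard electrophile MOMCl; the symmetric diol gives a single bis-ether.

**Step 9**
Reactants: 16 bis-MOM ether; 17 N-methoxy-N-methylacetamide
Product: 19 1-{6-methoxy-2,4-bis(methoxymethoxy)-3-[(2R)-lavandulyl]phenyl}ethan-1-one, via aryllithium 18 (not isolated)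
Conditions: n-BuLi (1.2 equiv), THF, 0 °C; then 17 (1.5 equiv), −78 to 0 °C; aq. NH4Cl
Reagents that add atoms: none
Why: Directed ortho-metalation removes the ring hydrogen flanked by a MOM ether and the methoxy group (the two such positions are equivalent by symmetry), and the aryllithium is acylated in a Weinreb ketone synthesis whose chelated adduct prevents over-addition.

**Step 10**
Reactants: 19 bis-MOM acetophenone
Product: 20 1-{2-hydroxy-6-methoxy-4-(methoxymethoxy)-3-[(2R)-lavandulyl]phenyl}ethan-1-one
Conditions: HCl (0.1 M in MeOH), 0 °C to rt, stopped at mono-deprotection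
Reagents that add atoms: none
Why: Chemoselective acid-catalysed acetal cleavage, in which the MOM ether ortho to the acetyl group, crowded between two substituents and assisted by hydrogen bonding to the carbonyl, should be lost well before the 4-MOM ether, while the freed phenol is held in a chelate and should not add to the isopropenyl group.

**Step 11**
Reactants: 21 2,4-dihydroxybenzaldehyde
Product: 22 2,4-bis(methoxymethoxy)benzaldehyde
Conditions: NaH (2.5 equiv), MOMCl (2.5 equiv), DMF, 0 °C to rt
Reagents that add atoms: chloromethyl methyl ether, COCCl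
Why: Williamson etherification of both phenolates, the hydrogen-bonded 2-OH included once it is deprotonated by the hydride.

**Step 12**
Reactants: 20 2-hydroxyacetophenone; 22 2,4-bis(methoxymethoxy)benzaldehyde
Product: 23 (2E)-3-[2,4-bis(methoxymethoxy)phenyl]-1-{2-hydroxy-6-methoxy-4-(methoxymethoxy)-3-[(2R)-lavandulyl]phenyl}prop-2-en-1-one
Conditions: KOH (aq. 50 %, excess), EtOH, rt
Reagents that add atoms: none
Why: Claisen–Schmidt condensation, in which the acetophenone enolate adds to the non-enolisable aldehyde and E1cB dehydration gives the (E)-chalcone; MOM ethers and the isolated alkenes are inert to hydroxide.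

**Step 13**
Reactants: 23 chalcone
Product: 24 2-[2,4-bis(methoxymethoxy)phenyl]-3-hydroxy-5-methoxy-7-(methoxymethoxy)-8-[(2R)-lavandulyl]-4H-chromen-4-one
Conditions: H2O2 (30 %, 6 equiv), NaOH (2 M, 6 equiv), MeOH, 0 °C to rt
Reagents that add atoms: hydrogen peroxide, OO
Why: Algar–Flynn–Oyamada oxidation, in which hydroperoxide oxidises the enone while the 2'-phenoxide closes the six-membered ring C at the β-carbon and the dihydroflavonol is dehydrogenated in situ; the electron-rich B ring should favour attack at the β-carbon, and alkaline peroxide does not touch the isolated alkenes.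

**Step 14**
Reactants: 24 MOM-protected flavonol
Product: 25 methylkushenol C
Conditions: HCl (ca. 1 M in MeOH), 40 °C, short reaction time
Reagents that add atoms: none
Why: Acid-catalysed acetal cleavage (transacetalisation to methanol) should remove the three MOM ethers under conditions mild enough to spare the aryl methyl ether and to avoid cyclisation of the 7-OH onto the lavandulyl alkenes.

**Compound list**
1 | (S)-limonene | C=C(C)[C@@H]1CC=C(C)CC1 | starting material
2 | (4S)-1-methyl-4-(prop-1-en-2-yl)-7-oxabicyclo[4.1.0]heptane (limonene 1,2-oxide, cis/trans mixture) | C=C(C)[C@@H]1CC2OC2(C)CC1 | intermediate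
3 | (4S)-1-methyl-4-(prop-1-en-2-yl)cyclohexane-1,2-diol | C=C(C)[C@@H]1CC(O)C(C)(O)CC1 | intermediate
4 | (3S)-6-oxo-3-(prop-1-en-2-yl)heptanal | C=C(C)[C@@H](CCC(C)=O)CC=O | intermediate
5 | isopropyltriphenylphosphonium iodide | CC(C)[P+](c1ccccc1)(c1ccccc1)c1ccccc1.[I-] | starting material
6 | isopropylidenetriphenylphosphorane | CC(C)=P(c1ccccc1)(c1ccccc1)c1ccccc1 | intermediate
7 | (5S)-8-methyl-5-(prop-1-en-2-yl)non-7-en-2-one | C=C(C)[C@H](CC=C(C)C)CCC(C)=O | intermediate
8 | lithium (5S)-8-methyl-5-(prop-1-en-2-yl)nona-1,7-dien-2-olate | C=C(C)[C@H](CC=C(C)C)CCC(=C)O[Li] | intermediate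
9 | trimethyl{[(5S)-8-methyl-5-(prop-1-en-2-yl)nona-1,7-dien-2-yl]oxy}silane | C=C(C)[C@H](CC=C(C)C)CCC(=C)O[Si](C)(C)C | intermediate
10 | malonyl dichloride | O=C(Cl)CC(=O)Cl | starting material
11 | (8S)-11-methyl-3,5-dioxo-8-(prop-1-en-2-yl)dodec-10-enoyl chloride | C=C(C)[C@H](CC=C(C)C)CCC(=O)CC(=O)CC(=O)Cl | intermediate
12 | 4-hydroxy-6-[(3S)-6-methyl-3-(prop-1-en-2-yl)hept-5-en-1-yl]-2H-pyran-2-one | C=C(C)[C@H](CC=C(C)C)CCc1cc(O)cc(=O)o1 | intermediate
13 | 4-methoxy-6-[(3S)-6-methyl-3-(prop-1-en-2-yl)hept-5-en-1-yl]-2H-pyran-2-one | C=C(C)[C@H](CC=C(C)C)CCc1cc(OC)cc(=O)o1 | intermediate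
14 | methyl (2E,8S)-3-methoxy-11-methyl-5-oxo-8-(prop-1-en-2-yl)dodeca-2,10-dienoate | C=C(C)[C@H](CC=C(C)C)CCC(=O)C/C(OC)=C\C(=O)OC | intermediate
15 | 5-methoxy-2-[(2R)-5-methyl-2-(prop-1-en-2-yl)hex-4-en-1-yl]benzene-1,3-diol | C=C(C)[C@H](CC=C(C)C)Cc1c(O)cc(OC)cc1O | intermediate
16 | 5-methoxy-1,3-bis(methoxymethoxy)-2-[(2R)-lavandulyl]benzene | C=C(C)[C@H](CC=C(C)C)Cc1c(OCOC)cc(OC)cc1OCOC | intermediate
17 | N-methoxy-N-methylacetamide | CC(=O)N(C)OC | starting material
18 | {6-methoxy-2,4-bis(methoxymethoxy)-3-[(2R)-lavandulyl]phenyl}lithium | C=C(C)[C@H](CC=C(C)C)Cc1c(OCOC)cc(OC)c([Li])c1OCOC | intermediate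
19 | 1-{6-methoxy-2,4-bis(methoxymethoxy)-3-[(2R)-lavandulyl]phenyl}ethan-1-one | C=C(C)[C@H](CC=C(C)C)Cc1c(OCOC)cc(OC)c(C(C)=O)c1OCOC | intermediate
20 | 1-{2-hydroxy-6-methoxy-4-(methoxymethoxy)-3-[(2R)-lavandulyl]phenyl}ethan-1-one | C=C(C)[C@H](CC=C(C)C)Cc1c(OCOC)cc(OC)c(C(C)=O)c1O | intermediate
21 | 2,4-dihydroxybenzaldehyde | O=Cc1ccc(O)cc1O | starting material
22 | 2,4-bis(methoxymethoxy)benzaldehyde | O=Cc1ccc(OCOC)cc1OCOC | intermediate
23 | (2E)-3-[2,4-bis(methoxymethoxy)phenyl]-1-{2-hydroxy-6-methoxy-4-(methoxymethoxy)-3-[(2R)-lavandulyl]phenyl}prop-2-en-1-one | C=C(C)[C@H](CC=C(C)C)Cc1c(OCOC)cc(OC)c(C(=O)/C=C/c2ccc(OCOC)cc2OCOC)c1O | intermediate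
24 | 2-[2,4-bis(methoxymethoxy)phenyl]-3-hydroxy-5-methoxy-7-(methoxymethoxy)-8-[(2R)-lavandulyl]-4H-chromen-4-one | C=C(C)[C@H](CC=C(C)C)Cc1c(OCOC)cc(OC)c2c(=O)c(O)c(-c3ccc(OCOC)cc3OCOC)oc12 | intermediate
25 | methylkushenol C, 2-(2,4-dihydroxyphenyl)-3,7-dihydroxy-5-methoxy-8-[(2R)-lavandulyl]-4H-chromen-4-one | C=C(C)[C@H](CC=C(C)C)Cc1c(O)cc(OC)c2c(=O)c(O)c(-c3ccc(O)cc3O)oc12 | target

**Count**
Total steps: 14. Longest linear sequence: 13 (steps 1–10 and 12–14).

**Steps most likely to fail**

Step 7 (the proposed new method). The opened keto ester may return to the lactone, or lose its ester to traces of hydroxide, faster than the side-chain enolate closes the ring, so that no carbocycle forms. The fallback uses known reactions only; it gives up the de novo ring and attaches the side chain to a purchased ring A. Every limonene-derived intermediate would need the same closure, so this fallback sets out from no numbered compound of the route but from two purchased materials, 5-methoxyresorcinol and racemic lavandulol, and it comes back at 16. 5-Methoxyresorcinol is protected (NaH, MOMCl, DMF) as 1-methoxy-3,5-bis(methoxymethoxy)benzene F1. F1 is lithiated between the two MOM ethers (n-BuLi, THF, 0 °C, directed ortho-metalation) and quenched with iodine to give 2-iodo-5-methoxy-1,3-bis(methoxymethoxy)benzene F2. Racemic lavandulol is resolved by lipase-catalysed acetylation with vinyl acetate, run beyond half conversion, and the slower-reacting enantiomer is recovered as (S)-lavandulol F3. An Appel reaction (PPh3, I2, imidazole) converts it into (3S)-3-(iodomethyl)-2,6-dimethylhepta-1,5-diene F4. Zinc insertion (Zn, LiCl, THF) gives [(2S)-5-methyl-2-(prop-1-en-2-yl)hex-4-en-1-yl]zinc iodide F5, and a palladium-catalysed Negishi coupling with F2 (Pd(OAc)2, SPhos, THF) should give 16, after which steps 9–14 follow unchanged. The stereocentre then comes from the resolution; its label changes from S to R only through the CIP priorities.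

Step 5. Hydrogen chloride released during the annulation may add to the two side-chain alkenes, and any internal enol silane from step 4 is carried into an isomeric pyranone. The fallback sets out from ketone 7 and comes back at 12 without acid chlorides. Crossed Claisen condensation of 7 with ethyl acetate (NaH, THF) acetylates the methyl group and gives (7S)-10-methyl-7-(prop-1-en-2-yl)undec-9-ene-2,4-dione F6. Its dianion (LDA, 2.2 equiv, THF, −78 to 0 °C), formed at the terminal methyl group, is carboxylated with CO2 to (8S)-11-methyl-3,5-dioxo-8-(prop-1-en-2-yl)dodec-10-enoic acid F7. Cyclodehydration with 1,1'-carbonyldiimidazole in THF closes the lactone to 12.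

Step 13. With the 6'-methoxy group present, ring closure through the α-carbon to a five-membered ring may outrun closure at the β-carbon. The fallback sets out from 16 and from aldehyde 22 and comes back at 25; it installs the C3 oxygen before ring C is made, so no chalcone is involved. Aryllithium 18, made from 16 as in step 9, is acylated with N-methoxy-N-methyl-2-(methoxymethoxy)acetamide to give 1-{6-methoxy-2,4-bis(methoxymethoxy)-3-[(2R)-lavandulyl]phenyl}-2-(methoxymethoxy)ethan-1-one F8. Dilute methanolic HCl, as in step 10, frees the chelated phenol to give 1-{2-hydroxy-6-methoxy-4-(methoxymethoxy)-3-[(2R)-lavandulyl]phenyl}-2-(methoxymethoxy)ethan-1-one F9. Pinnick oxidation of 22 (NaClO2, NaH2PO4, 2-methylbut-2-ene) gives 2,4-bis(methoxymethoxy)benzoic acid F10. Steglich esterification of F9 with F10 (EDC, DMAP) gives the aryl ester 2-[(methoxymethoxy)acetyl]-3-methoxy-5-(methoxymethoxy)-6-[(2R)-lavandulyl]phenyl 2,4-bis(methoxymethoxy)benzoate F11. Baker–Venkataraman rearrangement (LiHMDS, THF) gives the diketone 1-[2,4-bis(methoxymethoxy)phenyl]-3-{2-hydroxy-6-methoxy-4-(methoxymethoxy)-3-[(2R)-lavandulyl]phenyl}-2-(methoxymethoxy)propane-1,3-dione F12. Methanolic HCl then effects cyclodehydration and removal of all four MOM groups in one operation to give 25.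

Further compounds
F1 | step 7 | 1-methoxy-3,5-bis(methoxymethoxy)benzene | COCOc1cc(OC)cc(OCOC)c1
F2 | step 7 | 2-iodo-5-methoxy-1,3-bis(methoxymethoxy)benzene | COCOc1cc(OC)cc(OCOC)c1I
F3 | step 7 | (S)-lavandulol, (2S)-5-methyl-2-(prop-1-en-2-yl)hex-4-en-1-ol | C=C(C)[C@H](CC=C(C)C)CO
F4 | step 7 | (3S)-3-(iodomethyl)-2,6-dimethylhepta-1,5-diene | C=C(C)[C@H](CC=C(C)C)CI
F5 | step 7 | [(2S)-5-methyl-2-(prop-1-en-2-yl)hex-4-en-1-yl]zinc iodide | C=C(C)[C@H](CC=C(C)C)C[Zn]I
F6 | step 5 | (7S)-10-methyl-7-(prop-1-en-2-yl)undec-9-ene-2,4-dione | C=C(C)[C@H](CC=C(C)C)CCC(=O)CC(C)=O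
F7 | step 5 | (8S)-11-methyl-3,5-dioxo-8-(prop-1-en-2-yl)dodec-10-enoic acid | C=C(C)[C@H](CC=C(C)C)CCC(=O)CC(=O)CC(=O)O
F8 | step 13 | 1-{6-methoxy-2,4-bis(methoxymethoxy)-3-[(2R)-lavandulyl]phenyl}-2-(methoxymethoxy)ethan-1-one | C=C(C)[C@H](CC=C(C)C)Cc1c(OCOC)cc(OC)c(C(=O)COCOC)c1OCOC
F9 | step 13 | 1-{2-hydroxy-6-methoxy-4-(methoxymethoxy)-3-[(2R)-lavandulyl]phenyl}-2-(methoxymethoxy)ethan-1-one | C=C(C)[C@H](CC=C(C)C)Cc1c(OCOC)cc(OC)c(C(=O)COCOC)c1O
F10 | step 13 | 2,4-bis(methoxymethoxy)benzoic acid | O=C(O)c1ccc(OCOC)cc1OCOC
F11 | step 13 | 2-[(methoxymethoxy)acetyl]-3-methoxy-5-(methoxymethoxy)-6-[(2R)-lavandulyl]phenyl 2,4-bis(methoxymethoxy)benzoate | C=C(C)[C@H](CC=C(C)C)Cc1c(OCOC)cc(OC)c(C(=O)COCOC)c1OC(=O)c2ccc(OCOC)cc2OCOC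
F12 | step 13 | 1-[2,4-bis(methoxymethoxy)phenyl]-3-{2-hydroxy-6-methoxy-4-(methoxymethoxy)-3-[(2R)-lavandulyl]phenyl}-2-(methoxymethoxy)propane-1,3-dione | C=C(C)[C@H](CC=C(C)C)Cc1c(OCOC)cc(OC)c(C(=O)C(OCOC)C(=O)c2ccc(OCOC)cc2OCOC)c1O
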